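**Plan** (daucane numbering: C1 = CMe ring-fusion carbon, C2/C3 = ring CH2, C4 = C(OH)iPr, C5 = ring-fusion CH, C6 = CH–O, C7 = CH2, C8 = C(Me)=, C9 = =CH, C10 = CH2)
- Retrosynthesis cuts the vanillate C–O bond, then C3–C4 of the cyclopentane (Barbier closure), then C1–C10 and C5–C6 of the cycloheptene together in one [5+2] event, then the O–Si–O tether.
- Forward: the cycloheptene arises first, fused to a temporary 1,3-dioxa-2-silacyclohexane; the cyclopentane is closed second; the aroyl group is joined last.
- Enabling feature: O-4 and O-6 are 1,3-related across C5, so a silylene can link a C4 enol oxygen to the C6 oxygen; C6(O)–C7–C8(Me)=C9–C10 is the retron of a 2-siloxy-vinylcyclopropane.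
- Stereochemistry: C6 comes from a lipase-resolved cyclopropanol. The trans ring fusion (C1/C5) comes from suprafacial addition to an (E)-trisubstituted alkene, its sense relayed from C6; the cyclopropane C2 centre is erased (stereoconvergent). C4 comes from the chelation-controlled Barbier closure.

Key step: step 6

Remark: the facial sense of step 6 (H-5/H-6 anti) is an assumption argued from ring strain, and the cyclopropanol enantiomer is chosen on that basis.

Step 1
Reactants: 1 tert-butyl(but-3-yn-1-yloxy)dimethylsilane; 2 2-methylpropanoyl chloride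
Product: 4 (4E)-7-[(tert-butyldimethylsilyl)oxy]-2,5-dimethylhept-4-en-3-one, via alkenylalane 3 (not isolated)
Conditions: AlMe3 (2 equiv), Cp2ZrCl2 (0.2 equiv), CH2Cl2, 0 °C → rt; then ZnCl2, THF, 2, Pd(PPh3)4 (5 mol %), 0 °C → rt
Reagents that add atoms: trimethylaluminium, C[Al](C)C
Why: Negishi carboalumination adds Me and Al syn across the terminal alkyne (Me at the internal carbon), and the Pd-catalysed acylation of the derived alkenylzinc keeps the geometry, fixing the (E)-alkene that later encodes the trans ring fusion.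

Step 2
Reactants: 5 (2E)-2-methylbut-2-enal
Product: 6 trimethyl[(2-methylbuta-1,3-dien-1-yl)oxy]silane (E/Z mixture)
Conditions: TMSOTf, Et3N, Et2O, 0 °C
Reagents that add atoms: trimethylsilyl trifluoromethanesulfonate, C[Si](C)(C)OS(=O)(=O)C(F)(F)F
Why: soft enolisation (γ-deprotonation and O-silylation) of the enal should give the 1-siloxy-1,3-diene, as in the standard preparation of 1-silyloxybutadienes.

Step 3
Reactants: 6 trimethyl[(2-methylbuta-1,3-dien-1-yl)oxy]silane
Product: 8 rac-2-ethenyl-2-methylcyclopropan-1-ol (cis/trans mixture), via cyclopropyl silyl ether 7 (not isolated)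
Conditions: Et2Zn (1.05 equiv), CH2I2 (1.05 equiv), Et2O, 0 °C; then MeOH, citric acid (cat.), 0 °C
Reagents that add atoms: diiodomethane, ICI
Why: the Furukawa variant of the Simmons–Smith cyclopropanation should attack the electron-rich enol ether C=C in preference to the terminal vinyl group, and mild methanolysis frees the cyclopropanol; no control is needed at C2 because it becomes sp2 in step 6.

Step 4
Reactants: 8 rac-2-ethenyl-2-methylcyclopropan-1-ol
Product: 9 (1S)-2-ethenyl-2-methylcyclopropan-1-ol (both C2 epimers)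
Conditions: Burkholderia cepacia lipase, vinyl acetate, t-BuOMe, rt, stopped near half conversion; chromatography
Reagents that add atoms: none
Why: lipase-catalysed kinetic resolution should acylate the (1R)-alcohols (quaternary C2 as the large, ring CH2 as the medium substituent of the empirical size rule) and leave the (1S)-carbinol centre, the future C6.

Step 5
Reactants: 4 (4E)-7-[(tert-butyldimethylsilyl)oxy]-2,5-dimethylhept-4-en-3-one; 9 (1S)-2-ethenyl-2-methylcyclopropan-1-ol
Product: 11 {[(1S)-2-ethenyl-2-methylcyclopropyl]oxy}{[(4E)-7-[(tert-butyldimethylsilyl)oxy]-2,5-dimethylhepta-2,4-dien-3-yl]oxy}di(propan-2-yl)silane, via chlorosilyl dienol ether 10 (not isolated)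
Conditions: LDA, THF, −78 °C; iPr2SiCl2 (3 equiv), −78 → 0 °C; volatiles removed; then 9, imidazole, CH2Cl2, 0 °C → rt
Reagents that add atoms: dichlorodi(propan-2-yl)silane, CC(C)[Si](Cl)(Cl)C(C)C
Why: kinetic α′-deprotonation of the enone should give the cross-conjugated dienolate, which is O-silylated by the excess dichlorosilane, and the remaining Si–Cl bond is displaced by the cyclopropanol (sequential assembly of an unsymmetrical silylene tether).

Step 6
Reactants: 11 {[(1S)-2-ethenyl-2-methylcyclopropyl]oxy}{[(4E)-7-[(tert-butyldimethylsilyl)oxy]-2,5-dimethylhepta-2,4-dien-3-yl]oxy}di(propan-2-yl)silane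
Product: 12 (4aS,5S,9aS)-5-{2-[(tert-butyldimethylsilyl)oxy]ethyl}-5,8-dimethyl-2,2-di(propan-2-yl)-4-(propan-2-ylidene)-4,4a,5,6,9,9a-hexahydrocyclohepta[d][1,3,2]dioxasiline
Conditions: [Rh(CO)2Cl]2 (5 mol %), toluene, 80 °C, degassed
Reagents that add atoms: none
Why: Proposed new method: Rh(I) should insert into the cyclopropane bond between the siloxy-bearing carbon and the vinyl-bearing quaternary carbon (favoured by the tether and the donor oxygen) to give a σ-alkyl/π-allyl rhodacycle, the tethered (E)-alkene should insert suprafacially into the Rh–allyl bond (C1–C10) and reductive elimination should form C5–C6; the closest known reaction type is the Rh-catalysed intramolecular [5+2] cycloaddition of ene–vinylcyclopropanes, including substrates tethered through a cyclopropane carbon, extended here to a 2-siloxy-vinylcyclopropane, a trisubstituted alkene and a silylene tether. The cycloheptene closes by C–C reductive elimination from an eight-membered rhodacycle (formal [5+2]) and the 1,3-dioxa-2-silacyclohexane closes through the same C5–C6 bond (six-membered, exo with respect to the tether). C1 and C5 are set relative to each other by syn addition across the (E)-alkene, which puts the silyloxyethyl arm and C4 trans on the new ring; C6 keeps the configuration of the cyclopropanol carbinol (retention in oxidative addition and in reductive elimination); the facial sense should be relayed from C6 because only the trans-diequatorial fusion of the tether ring (H-5/H-6 anti) avoids a syn-axial clash of O-6 or C4 with the C1 methyl. The cyclopropane C2 centre becomes the sp2 C8, so both C2 epimers of 11 should converge on one adduct. The step needs C6–C8 rather than C7–C8 cleavage, [5+2] rather than [3+2] closure and no β-hydride elimination: [3+2] closure would create two adjacent quaternary carbons, and the alkyl–rhodium at C5 is flanked by the sp2 C4 and the quaternary C1 and has no β-hydrogen.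

Step 7
Reactants: 12 (4aS,5S,9aS)-5-{2-[(tert-butyldimethylsilyl)oxy]ethyl}-5,8-dimethyl-2,2-di(propan-2-yl)-4-(propan-2-ylidene)-4,4a,5,6,9,9a-hexahydrocyclohepta[d][1,3,2]dioxasiline
Product: 13 1-[(1S,2S,7S)-2-hydroxy-7-(2-hydroxyethyl)-4,7-dimethylcyclohept-4-en-1-yl]-2-methylpropan-1-one
Conditions: HF·pyridine, pyridine, THF, 0 °C → rt
Reagents that add atoms: none
Why: fluoride should cleave both Si–O bonds of the silylene (the enol ether is protonated at carbon to release the isopropyl ketone) and the primary TBS ether; the buffered medium guards against epimerisation at C5 and retro-aldol cleavage of the β-hydroxy ketone.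

Step 8
Reactants: 13 1-[(1S,2S,7S)-2-hydroxy-7-(2-hydroxyethyl)-4,7-dimethylcyclohept-4-en-1-yl]-2-methylpropan-1-one
Product: 14 1-[(1S,2S,7S)-2-hydroxy-7-(2-iodoethyl)-4,7-dimethylcyclohept-4-en-1-yl]-2-methylpropan-1-one
Conditions: I2, PPh3, imidazole, CH2Cl2, 0 °C
Reagents that add atoms: iodine, II
Why: Appel-type iodination should be selective for the primary alcohol over the hindered secondary carbinol and runs under near-neutral conditions.

Step 9
Reactants: 14 1-[(1S,2S,7S)-2-hydroxy-7-(2-iodoethyl)-4,7-dimethylcyclohept-4-en-1-yl]-2-methylpropan-1-one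
Product: 15 (3R,3aS,4S,8aR)-6,8a-dimethyl-3-(propan-2-yl)-1,2,3,3a,4,5,8,8a-octahydroazulene-3,4-diol (jaeschkeanadiol)
Conditions: SmI2 (2.5 equiv), HMPA, THF, −78 → 0 °C
Reagents that add atoms: none
Why: the SmI2-promoted intramolecular Barbier reaction should close the cyclopentane by 5-exo addition to the ketone; Sm(III) chelation between the C6 oxygen and the carbonyl oxygen, reinforced by the isopropyl group avoiding C6 and the C1 methyl, should place the new hydroxyl cis to C6, and the trans fusion follows from the trans arms set in step 6.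

Step 10
Reactants: 15 (3R,3aS,4S,8aR)-6,8a-dimethyl-3-(propan-2-yl)-1,2,3,3a,4,5,8,8a-octahydroazulene-3,4-diol; 16 4-(acetyloxy)-3-methoxybenzoic acid
Product: 17 (3R,3aS,4S,8aR)-3-hydroxy-6,8a-dimethyl-3-(propan-2-yl)-1,2,3,3a,4,5,8,8a-octahydroazulen-4-yl 4-(acetyloxy)-3-methoxybenzoate
Conditions: DCC, DMAP, CH2Cl2, rt → 40 °C
Reagents that add atoms: none
Why: Steglich esterification should acylate only the secondary hydroxyl, since the tertiary alcohol is inert and the phenol is masked as its acetate.

Step 11
Reactants: 17 (3R,3aS,4S,8aR)-3-hydroxy-6,8a-dimethyl-3-(propan-2-yl)-1,2,3,3a,4,5,8,8a-octahydroazulen-4-yl 4-(acetyloxy)-3-methoxybenzoate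
Product: 18 teferin, (3R,3aS,4S,8aR)-3-hydroxy-6,8a-dimethyl-3-(propan-2-yl)-1,2,3,3a,4,5,8,8a-octahydroazulen-4-yl 4-hydroxy-3-methoxybenzoate
Conditions: K2CO3 (cat.), MeOH, 0 °C
Reagents that add atoms: none
Why: methanolysis of the aryl acetate should be far faster than that of the hindered secondary aroate, so the phenol is freed selectively.

**Compound list**
1 | tert-butyl(but-3-yn-1-yloxy)dimethylsilane | C#CCCO[Si](C)(C)C(C)(C)C | starting material
2 | 2-methylpropanoyl chloride | CC(C)C(Cl)=O | starting material
3 | [(1E)-4-[(tert-butyldimethylsilyl)oxy]-2-methylbut-1-en-1-yl]dimethylalane | C[Al](C)/C=C(\C)CCO[Si](C)(C)C(C)(C)C | intermediate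
4 | (4E)-7-[(tert-butyldimethylsilyl)oxy]-2,5-dimethylhept-4-en-3-one | CC(C)C(=O)/C=C(\C)CCO[Si](C)(C)C(C)(C)C | intermediate
5 | (2E)-2-methylbut-2-enal | C/C=C(\C)C=O | starting material
6 | trimethyl[(2-methylbuta-1,3-dien-1-yl)oxy]silane (E/Z mixture) | C=CC(C)=CO[Si](C)(C)C | intermediate
7 | [(2-ethenyl-2-methylcyclopropyl)oxy]trimethylsilane (racemic, cis/trans) | C=CC1(C)CC1O[Si](C)(C)C | intermediate
8 | rac-2-ethenyl-2-methylcyclopropan-1-ol (cis/trans) | C=CC1(C)CC1O | intermediate
9 | (1S)-2-ethenyl-2-methylcyclopropan-1-ol (both C2 epimers) | O[C@H]1CC1(C)C=C | intermediate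
10 | chloro{[(4E)-7-[(tert-butyldimethylsilyl)oxy]-2,5-dimethylhepta-2,4-dien-3-yl]oxy}di(propan-2-yl)silane | CC(C)[Si](Cl)(C(C)C)OC(=C(C)C)/C=C(\C)CCO[Si](C)(C)C(C)(C)C | intermediate
11 | {[(1S)-2-ethenyl-2-methylcyclopropyl]oxy}{[(4E)-7-[(tert-butyldimethylsilyl)oxy]-2,5-dimethylhepta-2,4-dien-3-yl]oxy}di(propan-2-yl)silane | CC(C)[Si](C(C)C)(O[C@H]1CC1(C)C=C)OC(=C(C)C)/C=C(\C)CCO[Si](C)(C)C(C)(C)C | intermediate
12 | (4aS,5S,9aS)-5-{2-[(tert-butyldimethylsilyl)oxy]ethyl}-5,8-dimethyl-2,2-di(propan-2-yl)-4-(propan-2-ylidene)-4,4a,5,6,9,9a-hexahydrocyclohepta[d][1,3,2]dioxasiline | CC(C)[Si]1(C(C)C)O[C@H]2CC(C)=CC[C@@](C)(CCO[Si](C)(C)C(C)(C)C)[C@@H]2C(=C(C)C)O1 | intermediate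
13 | 1-[(1S,2S,7S)-2-hydroxy-7-(2-hydroxyethyl)-4,7-dimethylcyclohept-4-en-1-yl]-2-methylpropan-1-one | O[C@H]1CC(C)=CC[C@@](C)(CCO)[C@@H]1C(=O)C(C)C | intermediate
14 | 1-[(1S,2S,7S)-2-hydroxy-7-(2-iodoethyl)-4,7-dimethylcyclohept-4-en-1-yl]-2-methylpropan-1-one | O[C@H]1CC(C)=CC[C@@](C)(CCI)[C@@H]1C(=O)C(C)C | intermediate
15 | (3R,3aS,4S,8aR)-6,8a-dimethyl-3-(propan-2-yl)-1,2,3,3a,4,5,8,8a-octahydroazulene-3,4-diol | O[C@H]1CC(C)=CC[C@@]2(C)CC[C@@](O)(C(C)C)[C@H]12 | intermediate
16 | 4-(acetyloxy)-3-methoxybenzoic acid | COc1cc(C(=O)O)ccc1OC(C)=O | starting material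
17 | (3R,3aS,4S,8aR)-3-hydroxy-6,8a-dimethyl-3-(propan-2-yl)-1,2,3,3a,4,5,8,8a-octahydroazulen-4-yl 4-(acetyloxy)-3-methoxybenzoate | COc1cc(C(=O)O[C@H]2CC(C)=CC[C@@]3(C)CC[C@@](O)(C(C)C)[C@H]23)ccc1OC(C)=O | intermediate
18 | teferin | COc1cc(C(=O)O[C@H]2CC(C)=CC[C@@]3(C)CC[C@@](O)(C(C)C)[C@H]23)ccc1O | target

**Totals**
Total step count: 11. Longest linear sequence: 10 steps (steps 2–11).

**Steps most likely to fail**

Step 6. The hindered trisubstituted alkene may fail to insert into the allyl–rhodium bond, so that the rhodacycle collapses by cyclopropane isomerisation or ring opening, or the addition may take the opposite facial sense. The fallback gives up the one-step union and builds the ring stepwise by known reactions; it sets out from 4 and comes back at 13. Hosomi–Sakurai conjugate allylation of 4 (allyltrimethylsilane, TiCl4) would give the racemic β-allyl ketone F1. Kinetic enolisation at the CH2 between the carbonyl and the quaternary carbon (LDA, −78 °C) and aldol addition to 3-methylbut-3-enal would give the β-hydroxy ketone F2 as a diastereomer mixture. Ring-closing metathesis with a second-generation ruthenium carbene catalyst would close the trisubstituted cycloheptene, and the isomer with the relative configuration of 13 would be separated as the racemic silyl ether F3. Lipase-catalysed acylation would remove the unwanted enantiomer and leave the (2S)-carbinol F4, and TBAF would give 13. This fallback has no built-in control of C5 relative to C1 and relies on separation.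

Step 5. Enolisation may occur at the γ-position instead of α′, or the labile chlorosilane and mixed silyl enol ether may hydrolyse during assembly. The fallback makes the silyl enol ether by conjugate hydrosilylation instead of enolate chemistry; it sets out from 1 and 9 and comes back at 11. The protocol of step 1 with 2-methylprop-2-enoyl chloride would give the cross-conjugated dienone F5. Silylation of 9 with chlorodi(propan-2-yl)silane and imidazole would give the hydrosilane F6. Copper hydride-catalysed 1,4-hydrosilylation of the less hindered isopropenyl enone terminus of F5 with F6 would then deliver 11 regiospecifically.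

Step 9. The alkylsamarium may be protonated by the free C6 hydroxyl before it adds, or the ketyl may trigger retro-aldol or elimination pathways. The fallback replaces the samarium closure with an anionic cyclisation on a protected substrate; it sets out from 14 and comes back at 15. Silylation (TESCl, imidazole) would give the silyl ether F7. Iodine–lithium exchange with t-BuLi at −100 °C, which should outpace carbonyl addition, followed by intramolecular addition to the ketone (steric control, isopropyl anti to C6 and the C1 methyl) would give the cyclised silyl ether F8, and TBAF would give 15.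

**Further compounds**
F1 | step 6 | rac-5-{2-[(tert-butyldimethylsilyl)oxy]ethyl}-2,5-dimethyloct-7-en-3-one | CC(C)C(=O)CC(C)(CC=C)CCO[Si](C)(C)C(C)(C)C
F2 | step 6 | aldol adduct of F1 with 3-methylbut-3-enal (diastereomer mixture) | CC(C)C(=O)C(C(O)CC(C)=C)C(C)(CC=C)CCO[Si](C)(C)C(C)(C)C
F3 | step 6 | racemic 1-[2-hydroxy-7-{2-[(tert-butyldimethylsilyl)oxy]ethyl}-4,7-dimethylcyclohept-4-en-1-yl]-2-methylpropan-1-one, relative configuration as in 13 | OC1CC(C)=CCC(C)(CCO[Si](C)(C)C(C)(C)C)C1C(=O)C(C)C
F4 | step 6 | 1-[(1S,2S,7S)-7-{2-[(tert-butyldimethylsilyl)oxy]ethyl}-2-hydroxy-4,7-dimethylcyclohept-4-en-1-yl]-2-methylpropan-1-one | O[C@H]1CC(C)=CC[C@@](C)(CCO[Si](C)(C)C(C)(C)C)[C@@H]1C(=O)C(C)C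
F5 | step 5 | (4E)-7-[(tert-butyldimethylsilyl)oxy]-2,5-dimethylhepta-1,4-dien-3-one | C=C(C)C(=O)/C=C(\C)CCO[Si](C)(C)C(C)(C)C
F6 | step 5 | {[(1S)-2-ethenyl-2-methylcyclopropyl]oxy}di(propan-2-yl)silane | CC(C)[SiH](C(C)C)O[C@H]1CC1(C)C=C
F7 | step 9 | 1-[(1S,2S,7S)-7-(2-iodoethyl)-4,7-dimethyl-2-[(triethylsilyl)oxy]cyclohept-4-en-1-yl]-2-methylpropan-1-one | CC[Si](CC)(CC)O[C@H]1CC(C)=CC[C@@](C)(CCI)[C@@H]1C(=O)C(C)C
F8 | step 9 | (3R,3aS,4S,8aR)-6,8a-dimethyl-3-(propan-2-yl)-4-[(triethylsilyl)oxy]-1,2,3,3a,4,5,8,8a-octahydroazulen-3-ol | CC[Si](CC)(CC)O[C@H]1CC(C)=CC[C@@]2(C)CC[C@@](O)(C(C)C)[C@H]12
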